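The numbers in the tables come from a simulation with made-up constants; noise was put on by code.

- D is a small charge, 0.073 mol% of X, so each D must turn over many times in this flask, and I want the rate of making Z per D charged.

all flasks: X 26 mM; G 1.05 equiv; D 0.073 mol%
- eta: the very flask that is asked about, followed so far
- flask: 

- eta (time / h: Z / %, X / %): 2.00: 0.9, 55.2; 4.00: 3.8, 38.0; 6.00: 7.0, 28.5; 8.00: 9.7, 22.9; 10.0: 11.9, 18.4

(each reading ± 0.5 percentage points)

* factor on the rate of making Z when 20% of the X are converted if D is charged twice over
* factor on the rate when 20% of the X are converted if D is charged at 0.015 mol% instead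

- no earlier run changes the charge of D; that part of a forecast is a guess

- From 4.00 h to 10.0 h, Z climbs almost in a straight line, so I freeze its rate at v = 0.351 mM h⁻¹, while X falls to half of its reading at 4.00 h.
- My objection is that the line may sag: Z gains 3.2 percentage points from 4.00 h to 6.00 h and 2.2 points from 8.00 h to 10.0 h. Each reading carries a scatter of 0.5 points, so I keep v as a mean over the plateau.
- Dividing v by the D charged gives the plateau turnover rate τ = 18.5 h⁻¹, the usual turnover frequency.
- The next objection is that the question concerns 20% conversion, and X already reads 55.2% at 2.00 h, so that point lies before the first reading.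
- That early stretch is not on the plateau: a flat rate from the start gives 2.70% of Z at 2.00 h, and the reading is 0.9%, with a scatter of 0.5 points.
- So I write the rate at that point as τ times the D charged times a share still filling. More D raises the first factor in proportion. If D also fills the share, the factor climbs toward the square.
- My guess for doubling is therefore between 2 and 4, and for the lower charge between 0.205 and 0.0422. No run tests this.
- The forecast says 1.9 (1.2 to 2.3) and 0.24 (0.15 to 0.7), and it adds: “No run varies D, so this is a guess.” Its doubling value lies below my bracket.
- The flask gives 2.83 and 0.0642, beyond the forecast's ranges.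

    G + L → D + Z (k = 0.636 M⁻¹ s⁻¹)
    2 X → J (k = 0.00163 M⁻¹ s⁻¹)
    X + D ⇌ D + E (K = 1.04, k = 1.34 M⁻¹ s⁻¹)
    D + E ⇌ L (K = 482 M⁻¹, k = 3.60 M⁻¹ s⁻¹)

- In this flask, X + D gave E while 2 X gave J, which used X 2.5 times as fast as the forward X + D step at 1.87 h, and D + E relaxed with L in 0.946 min against 4.70 h for the step before. L held 25.5% of the catalyst at 2.00 h and 28.3% at 10.0 h, and G + L, at 63 h⁻¹ per L with G as charged and with G at 88.9% of its charge, then gave 15.8 h⁻¹ per D charged against τ = 18.5 h⁻¹, falling to 9.12 h⁻¹ at 20.0 h, with L at 18.0%, G at 80.4% and Z at 20.6%.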